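Numbering used (furo[3,4-c]furan-1-one): C1(=O), O2, C3 (trihydroxyphenyl), C3a, C4H2, O5, C6 (dihydroxyphenyl), C6a.
Cuts, in retrosynthetic order: five O–benzyl bonds; C6a–H back to C6a–I; O5–C6 together with C6a–I (iodoetherification of an (E)-C6=C6a benzylidene lactone by its C4 hydroxyl); C4–OH back to an acyl oxazolidinone; O2–C1 and C3–C3a (aldol/lactonisation); C6=C6a (Stobbe condensation).
Forward: Stobbe chain assembly, auxiliary attachment, aldol that closes the γ-lactone (first ring), reductive release of C4–OH, then the tetrahydrofuran is closed last.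
Enabling feature: the E C6=C6a double bond lies between the electron-rich 3,4-dioxygenated aryl ring and the lactone C1=O and is homoallylic to O5, so opening of an iodonium at benzylic C6 by O5 closes a five-membered ring.
Stereochemistry: C3 and C3a from the syn-aldol with (S)-4-benzyloxazolidin-2-one; C6 from anti addition across the E alkene; C6a from the enforced cis ring fusion on radical deiodination.

Key step: step 5

Assumption: all five phenols are carried as benzyl ethers, and aldehydes 1 and 7, diester 2 and oxazolidinone 4 are taken as commercial.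

Step 1
Reactants: 1 3,4-bis(benzyloxy)benzaldehyde; 2 dimethyl succinate
Product: 3 (E)-4-[3,4-bis(benzyloxy)phenyl]-3-(methoxycarbonyl)but-3-enoic acid
Conditions: NaOMe, MeOH, reflux; aq. HCl
Reagents that add atoms: none
Why: Stobbe condensation (aldol, lactonisation to the paraconic ester, E1cB ring opening) should give the half-ester with the free acid on the CH2 arm and the E alkene (aryl trans to CO2Me), the benzyl ethers being inert to methoxide.

Step 2
Reactants: 3 (E)-4-[3,4-bis(benzyloxy)phenyl]-3-(methoxycarbonyl)but-3-enoic acid; 4 (S)-4-benzyloxazolidin-2-one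
Product: 6 (S)-4-benzyl-3-{(E)-4-[3,4-bis(benzyloxy)phenyl]-3-(methoxycarbonyl)but-3-enoyl}oxazolidin-2-one, via mixed pivalic anhydride 5 (not isolated)
Conditions: PivCl, Et3N, THF, −20 °C; then 4, LiCl, −20 °C → rt
Reagents that add atoms: none
Why: N-acylation of an oxazolidinone through the mixed pivalic anhydride is standard, attack should occur at the less hindered acyl carbon, and the conjugated methyl ester and the E alkene are not touched.

Step 3
Reactants: 6 (S)-4-benzyl-3-{(E)-4-[3,4-bis(benzyloxy)phenyl]-3-(methoxycarbonyl)but-3-enoyl}oxazolidin-2-one; 7 3,4,5-tris(benzyloxy)benzaldehyde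
Product: 9 (S)-4-benzyl-3-{[(2S,3S,4E)-4-[3,4-bis(benzyloxy)benzylidene]-5-oxo-2-[3,4,5-tris(benzyloxy)phenyl]tetrahydrofuran-3-yl]carbonyl}oxazolidin-2-one, via syn-aldol hydroxy ester 8 (not isolated)
Conditions: Bu2BOTf, iPr2NEt, CH2Cl2, −78 → 0 °C; 7, −78 → 0 °C; pH 7 buffer/MeOH; PPTS (cat.), PhMe, 50 °C
Reagents that add atoms: none
Why: Evans syn-aldol: the Z(O) boron enolate should react through a chair Zimmerman–Traxler transition state on the face away from the auxiliary benzyl group to set C3a and C3 (2S,3S adduct 8), and the new hydroxyl then lactonises onto the neighbouring methyl ester with retention, the syn adduct giving the 2,3-trans lactone.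

Step 4
Reactants: 9 (S)-4-benzyl-3-{[(2S,3S,4E)-4-[3,4-bis(benzyloxy)benzylidene]-5-oxo-2-[3,4,5-tris(benzyloxy)phenyl]tetrahydrofuran-3-yl]carbonyl}oxazolidin-2-one
Product: 10 (3E,4R,5S)-3-[3,4-bis(benzyloxy)benzylidene]-4-(hydroxymethyl)-5-[3,4,5-tris(benzyloxy)phenyl]dihydrofuran-2(3H)-one
Conditions: LiBH4, MeOH (1 equiv), THF, −20 → 0 °C; aq. NH4Cl
Reagents that add atoms: none
Why: Reductive cleavage of an N-acyl oxazolidinone by LiBH4 is much faster than reduction of a conjugated γ-lactone, so the exocyclic imide carbonyl should become the C4 primary alcohol under non-hydrolytic, weakly basic conditions that leave the allylic C3a centre, the lactone and the E alkene intact, with the auxiliary recovered.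

Step 5
Reactants: 10 (3E,4R,5S)-3-[3,4-bis(benzyloxy)benzylidene]-4-(hydroxymethyl)-5-[3,4,5-tris(benzyloxy)phenyl]dihydrofuran-2(3H)-one
Product: 11 (3S,3aR,6R,6aR)-6-[3,4-bis(benzyloxy)phenyl]-6a-iodo-3-[3,4,5-tris(benzyloxy)phenyl]tetrahydro-1H,3H-furo[3,4-c]furan-1-one
Conditions: NIS, CH2Cl2, 0 °C → rt, dark
Reagents that add atoms: N-iodosuccinimide, O=C1CCC(=O)N1I
Why: Electrophilic iodine should add reversibly to either face of the C6=C6a benzylidene bond, and only the iodonium on the face opposite the CH2OH arm can be opened at benzylic C6 by the homoallylic hydroxyl; the closest known reaction types are the 5-endo iodoetherification of aryl-substituted homoallylic alcohols and the halohydrin or haloether formation of cinnamates. The tetrahydrofuran closes in a 5-endo-trig mode (both alkene carbons end in the new ring), which is feasible because the oxygen opens a three-membered iodonium, or the derived p-alkoxybenzyl cation, and not a planar π bond. C6 is set by anti addition across the E alkene (aryl cis to C3a): oxygen enters from the face of the CH2OH arm and the aryl group ends trans to C1, that is exo, and the same result is expected from a free benzylic cation because the aryl group then avoids the lactone carbonyl carbon rather than the long C–I bond. C6a receives iodine at the angular position anti to the new C–O bond, which already fixes the cis ring fusion that step 6 only has to keep. Regioselectivity (O to C6, I to C6a) is secured by the 4-benzyloxy group para to C6 and by ring size (attack at C6a would give an oxetane), facial selectivity by the tether, and chemoselectivity over iodination of the alkoxyarenes by the absence of acid and light.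

Step 6
Reactants: 11 (3S,3aR,6R,6aR)-6-[3,4-bis(benzyloxy)phenyl]-6a-iodo-3-[3,4,5-tris(benzyloxy)phenyl]tetrahydro-1H,3H-furo[3,4-c]furan-1-one
Product: 12 (3S,3aR,6S,6aS)-6-[3,4-bis(benzyloxy)phenyl]-3-[3,4,5-tris(benzyloxy)phenyl]tetrahydro-1H,3H-furo[3,4-c]furan-1-one
Conditions: Bu3SnH, AIBN (cat.), PhMe, 80 °C
Reagents that add atoms: none
Why: Radical chain dehalogenation: the tertiary α-lactone radical at C6a can accept hydrogen only on the convex face, because a trans-fused 3,7-dioxabicyclo[3.3.0]octanone is prohibitively strained, so the cis-fused 6aS centre should result while C3, C3a and C6 are untouched and no enolate (hence no β-alkoxide elimination) is formed.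

Step 7
Reactants: 12 (3S,3aR,6S,6aS)-6-[3,4-bis(benzyloxy)phenyl]-3-[3,4,5-tris(benzyloxy)phenyl]tetrahydro-1H,3H-furo[3,4-c]furan-1-one
Product: 13 (3S,3aR,6S,6aS)-6-(3,4-dihydroxyphenyl)-3-(3,4,5-trihydroxyphenyl)tetrahydro-1H,3H-furo[3,4-c]furan-1-one
Conditions: H2 (1 atm), 10% Pd/C, THF–MeOH, rt
Reagents that add atoms: none
Why: Hydrogenolysis of the five aryl benzyl ethers should be much faster than cleavage of the two benzylic alkyl C–O bonds (C3–O2 and C6–O5) under neutral conditions at 1 atm when stopped at the calculated uptake, so the free catechol and pyrogallol rings are released without touching a stereocentre.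

Compound list
1 | 3,4-bis(benzyloxy)benzaldehyde | O=Cc1ccc(OCc2ccccc2)c(OCc2ccccc2)c1 | starting material
2 | dimethyl succinate | COC(=O)CCC(=O)OC | starting material
3 | (E)-4-[3,4-bis(benzyloxy)phenyl]-3-(methoxycarbonyl)but-3-enoic acid | COC(=O)/C(CC(=O)O)=C/c1ccc(OCc2ccccc2)c(OCc2ccccc2)c1 | intermediate
4 | (S)-4-benzyloxazolidin-2-one | O=C1OC[C@H](Cc2ccccc2)N1 | starting material
5 | (E)-4-[3,4-bis(benzyloxy)phenyl]-3-(methoxycarbonyl)but-3-enoic pivalic anhydride | COC(=O)/C(CC(=O)OC(=O)C(C)(C)C)=C/c1ccc(OCc2ccccc2)c(OCc2ccccc2)c1 | intermediate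
6 | (S)-4-benzyl-3-{(E)-4-[3,4-bis(benzyloxy)phenyl]-3-(methoxycarbonyl)but-3-enoyl}oxazolidin-2-one | COC(=O)/C(CC(=O)N1[C@@H](Cc2ccccc2)COC1=O)=C/c1ccc(OCc2ccccc2)c(OCc2ccccc2)c1 | intermediate
7 | 3,4,5-tris(benzyloxy)benzaldehyde | O=Cc1cc(OCc2ccccc2)c(OCc2ccccc2)c(OCc2ccccc2)c1 | starting material
8 | (S)-4-benzyl-3-[(2S,3S)-2-{(E)-2-[3,4-bis(benzyloxy)phenyl]-1-(methoxycarbonyl)vinyl}-3-hydroxy-3-[3,4,5-tris(benzyloxy)phenyl]propanoyl]oxazolidin-2-one | O[C@H](c1cc(OCc2ccccc2)c(OCc2ccccc2)c(OCc2ccccc2)c1)[C@@H](C(=O)N1[C@@H](Cc2ccccc2)COC1=O)/C(C(=O)OC)=C\c1ccc(OCc2ccccc2)c(OCc2ccccc2)c1 | intermediate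
9 | (S)-4-benzyl-3-{[(2S,3S,4E)-4-[3,4-bis(benzyloxy)benzylidene]-5-oxo-2-[3,4,5-tris(benzyloxy)phenyl]tetrahydrofuran-3-yl]carbonyl}oxazolidin-2-one | O=C1O[C@H](c2cc(OCc3ccccc3)c(OCc3ccccc3)c(OCc3ccccc3)c2)[C@@H](C(=O)N2[C@@H](Cc3ccccc3)COC2=O)/C1=C\c1ccc(OCc2ccccc2)c(OCc2ccccc2)c1 | intermediate
10 | (3E,4R,5S)-3-[3,4-bis(benzyloxy)benzylidene]-4-(hydroxymethyl)-5-[3,4,5-tris(benzyloxy)phenyl]dihydrofuran-2(3H)-one | O=C1O[C@H](c2cc(OCc3ccccc3)c(OCc3ccccc3)c(OCc3ccccc3)c2)[C@@H](CO)/C1=C\c1ccc(OCc2ccccc2)c(OCc2ccccc2)c1 | intermediate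
11 | (3S,3aR,6R,6aR)-6-[3,4-bis(benzyloxy)phenyl]-6a-iodo-3-[3,4,5-tris(benzyloxy)phenyl]tetrahydro-1H,3H-furo[3,4-c]furan-1-one | O=C1O[C@H](c2cc(OCc3ccccc3)c(OCc3ccccc3)c(OCc3ccccc3)c2)[C@H]2CO[C@H](c3ccc(OCc4ccccc4)c(OCc4ccccc4)c3)[C@@]12I | intermediate
12 | (3S,3aR,6S,6aS)-6-[3,4-bis(benzyloxy)phenyl]-3-[3,4,5-tris(benzyloxy)phenyl]tetrahydro-1H,3H-furo[3,4-c]furan-1-one | O=C1O[C@H](c2cc(OCc3ccccc3)c(OCc3ccccc3)c(OCc3ccccc3)c2)[C@H]2CO[C@H](c3ccc(OCc4ccccc4)c(OCc4ccccc4)c3)[C@@H]12 | intermediate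
13 | (3S,3aR,6S,6aS)-6-(3,4-dihydroxyphenyl)-3-(3,4,5-trihydroxyphenyl)tetrahydro-1H,3H-furo[3,4-c]furan-1-one | O=C1O[C@H](c2cc(O)c(O)c(O)c2)[C@H]2CO[C@H](c3ccc(O)c(O)c3)[C@@H]12 | target

Total step count: 7. Longest linear sequence: 7 steps (1 and 2 → 3 → 6 → 9 → 10 → 11 → 12 → 13).

Steps most likely to fail

Step 5 (key step). Ring closure by the hydroxyl may not keep pace with reversible iodonium formation at the trisubstituted, carbonyl-conjugated C6=C6a bond (the aryl group is cis to the attacking arm). Iodination of the alkoxyarenes, or loss of anti stereospecificity through a long-lived benzylic cation, could then take over. The fallback sets out from 10 and returns at 12. The C=C bond is first reduced by conjugate hydride addition ([(Ph3P)CuH]6, PhMe, then aqueous work-up); protonation of the enolate on the face opposite the neighbouring CH2OH should favour the 3,4-cis epimer, (3R,4R,5S)-3-[3,4-bis(benzyloxy)benzyl]-4-(hydroxymethyl)-5-[3,4,5-tris(benzyloxy)phenyl]dihydrofuran-2(3H)-one F1. The ring is then closed oxidatively with DDQ (CH2Cl2, rt): hydride abstraction from the 3,4-bis(benzyloxy)benzyl CH2 gives a p-alkoxybenzyl cation, which the cis CH2OH should trap in a 5-exo closure with the aryl group exo, giving 12. A trans-3,4 epimer cannot close to a cis-fused bicycle and would be left behind.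

Step 4. Hydride may also attack the lactone carbonyl. The medium may deprotonate C3a of 9, which is both α to the imide and allylic, leading to double-bond migration or β-elimination of the lactone oxygen. The product alkoxide may also translactonise. The fallback sets out from 3 and returns at 12; it removes the alkene before the auxiliary chemistry and closes the ring by benzylic oxidation instead.
- Asymmetric hydrogenation of 3 (H2, cationic Rh(I)/Et-DuPhos, MeOH, ligand enantiomer chosen for the R acid) should give (R)-4-[3,4-bis(benzyloxy)phenyl]-3-(methoxycarbonyl)butanoic acid F2.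
- Acylation of 4 as in step 2 gives (S)-4-benzyl-3-{(R)-4-[3,4-bis(benzyloxy)phenyl]-3-(methoxycarbonyl)butanoyl}oxazolidin-2-one F3.
- Boron aldol with 7 and lactonisation as in step 3 gives (S)-4-benzyl-3-{[(2S,3S,4R)-4-[3,4-bis(benzyloxy)benzyl]-5-oxo-2-[3,4,5-tris(benzyloxy)phenyl]tetrahydrofuran-3-yl]carbonyl}oxazolidin-2-one F4, whose C3–H is no longer allylic.
- LiOH/H2O2 (THF–H2O, 0 °C) then gives (2S,3S,4R)-4-[3,4-bis(benzyloxy)benzyl]-5-oxo-2-[3,4,5-tris(benzyloxy)phenyl]tetrahydrofuran-3-carboxylic acid F5.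
- Acid-selective reduction with BH3·SMe2 gives the cis-benzyl alcohol F1 described above, which DDQ closes to 12 as in the fallback to step 5.

Step 7. Hydrogenolysis of the benzylic C3–O2 (lactone) and C6–O5 (ether) bonds may compete with O-debenzylation. The fallback sets out from 12 and ends at 13. Debenzylation is done without hydrogen by Lewis-acid dealkylation with a cation scavenger (BCl3, pentamethylbenzene, CH2Cl2, −78 °C, methanol quench); the benzyl cations are captured by the arene and no reducing agent is present.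

Further compounds
F1 | step 5 | (3R,4R,5S)-3-[3,4-bis(benzyloxy)benzyl]-4-(hydroxymethyl)-5-[3,4,5-tris(benzyloxy)phenyl]dihydrofuran-2(3H)-one | O=C1O[C@H](c2cc(OCc3ccccc3)c(OCc3ccccc3)c(OCc3ccccc3)c2)[C@@H](CO)[C@H]1Cc1ccc(OCc2ccccc2)c(OCc2ccccc2)c1
F2 | step 4 | (R)-4-[3,4-bis(benzyloxy)phenyl]-3-(methoxycarbonyl)butanoic acid | COC(=O)[C@@H](CC(=O)O)Cc1ccc(OCc2ccccc2)c(OCc2ccccc2)c1
F3 | step 4 | (S)-4-benzyl-3-{(R)-4-[3,4-bis(benzyloxy)phenyl]-3-(methoxycarbonyl)butanoyl}oxazolidin-2-one | COC(=O)[C@@H](CC(=O)N1[C@@H](Cc2ccccc2)COC1=O)Cc1ccc(OCc2ccccc2)c(OCc2ccccc2)c1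
F4 | step 4 | (S)-4-benzyl-3-{[(2S,3S,4R)-4-[3,4-bis(benzyloxy)benzyl]-5-oxo-2-[3,4,5-tris(benzyloxy)phenyl]tetrahydrofuran-3-yl]carbonyl}oxazolidin-2-one | O=C1O[C@H](c2cc(OCc3ccccc3)c(OCc3ccccc3)c(OCc3ccccc3)c2)[C@@H](C(=O)N2[C@@H](Cc3ccccc3)COC2=O)[C@H]1Cc1ccc(OCc2ccccc2)c(OCc2ccccc2)c1
F5 | step 4 | (2S,3S,4R)-4-[3,4-bis(benzyloxy)benzyl]-5-oxo-2-[3,4,5-tris(benzyloxy)phenyl]tetrahydrofuran-3-carboxylic acid | O=C1O[C@H](c2cc(OCc3ccccc3)c(OCc3ccccc3)c(OCc3ccccc3)c2)[C@@H](C(=O)O)[C@H]1Cc1ccc(OCc2ccccc2)c(OCc2ccccc2)c1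
F0 | step 7 | none | none
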